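Locants: lactone C1(=O), O2, C3 and benzene C3a–C7a (benzene = ring A, lactone = ring B); chain C1'–C6'; spiroketal O1'', C2'', C5'' (spiro), O6'', C7'' (rings C and D).
Last disconnection: rings C and D are closed together at C5'' from an open-chain 7',13'-dihydroxy-10'-ketone, whose two carbinol centres come from two (R)-epoxides joined through acetone dimethylhydrazone.
C1'–C2': cross-metathesis of (R)-5,7-dimethoxy-3-vinylphthalide with the terminal alkene of the keto bis-silyl ether, then diimide reduction.
Ring B: in one flask CO2 is set between C7a and C3 of an achiral (E)-cinnamyl carbonate (C7a–C1 by carboxylation of the aryl Grignard reagent, O2–C3 by palladium-catalysed asymmetric allylic lactonisation); the enabling feature is that ring B is CO2 bridging C7a, which lies between C3a and the C7 methoxy group and can be iodinated and metalated cleanly, and the benzylic carbon C3, which becomes the terminus of an η3-allyl unit when C1' and C2' are carried as a vinyl group, so that all allyl isomers funnel to one C3 configuration.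
Ring order: ring A is bought, ring B is formed in step 5, rings C and D in step 14.

Key step: step 5

Remark: the spiro carbon C5'' of a 2,7-dialkyl-1,6-dioxaspiro[4.4]nonane equilibrates under acid and no strong thermodynamic bias is expected between the wanted 5''S epimer (each alkyl group trans to the oxygen of the other ring) and the 5''R epimer. C5'' is therefore set in the last step by an equilibrate–separate–return loop in which the 5''R epimer is sent back to acid without being isolated, and the isolated target is not exposed to acid afterwards.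

Step 1
Reactants: 1 3,5-dimethoxybenzaldehyde
Product: 2 2-iodo-3,5-dimethoxybenzaldehyde
Conditions: NIS (1.0 equiv), CF3CO2H (cat.), MeCN, rt, dark
Reagents that add atoms: N-iodosuccinimide, O=C1CCC(=O)N1I
Why: Electrophilic aromatic iodination should go to C2 (equivalent to C6), which is ortho to one methoxy group and para to the other, because the position between the two methoxy groups is the more hindered one.

Step 2
Reactants: 2 2-iodo-3,5-dimethoxybenzaldehyde; 3 triethyl phosphonoacetate
Product: 4 ethyl (E)-3-(2-iodo-3,5-dimethoxyphenyl)prop-2-enoate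
Conditions: NaH, THF, 0 °C to rt
Reagents that add atoms: none
Why: Horner–Wadsworth–Emmons olefination of the aryl aldehyde with the stabilised phosphonate anion should give the E cinnamate, and the aryl iodide is inert to NaH.

Step 3
Reactants: 4 ethyl (E)-3-(2-iodo-3,5-dimethoxyphenyl)prop-2-enoate
Product: 5 (E)-3-(2-iodo-3,5-dimethoxyphenyl)prop-2-en-1-ol
Conditions: iBu2AlH (2.2 equiv), CH2Cl2, −78 °C; aq. potassium sodium tartrate work-up
Reagents that add atoms: none
Why: Hydride reduction of the conjugated ester with iBu2AlH at low temperature gives the allylic alcohol by 1,2-reduction without touching the aryl iodide or the alkene.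

Step 4
Reactants: 5 (E)-3-(2-iodo-3,5-dimethoxyphenyl)prop-2-en-1-ol
Product: 6 tert-butyl (E)-3-(2-iodo-3,5-dimethoxyphenyl)prop-2-en-1-yl carbonate
Conditions: Boc2O, Bu4NHSO4 (cat.), aq. NaOH, CH2Cl2, 0 °C to rt
Reagents that add atoms: di-tert-butyl dicarbonate, CC(C)(C)OC(=O)OC(=O)OC(C)(C)C
Why: Phase-transfer O-acylation of the primary allylic alcohol with Boc2O is the standard entry to tert-butyl allyl carbonates, the hindered leaving group wanted for allylic substitution.

Step 5
Reactants: 6 tert-butyl (E)-3-(2-iodo-3,5-dimethoxyphenyl)prop-2-en-1-yl carbonate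
Product: 9 (R)-5,7-dimethoxy-3-vinylisobenzofuran-1(3H)-one, via arylmagnesium chloride 7 (not isolated), via chloromagnesium carboxylate 8 (not isolated)
Conditions: iPrMgCl·LiCl (slight excess), THF, −20 to 0 °C; CO2 (1 atm), −20 to 0 °C; then Pd2(dba)3·CHCl3 (2.5 mol %), DACH-phenyl Trost ligand (7.5 mol %, the antipode that gives (R)-9), Bu4NCl, THF/CH2Cl2, 0 °C to rt
Reagents that add atoms: carbon dioxide, O=C=O
Why: Proposed new method: iodine–magnesium exchange at C7a (helped by chelation from the C7 methoxy group and harmless to the hindered tert-butyl carbonate) gives aryl Grignard 7, which captures CO2 to give carboxylate 8, and zerovalent palladium then ionises the allylic carbonate with loss of tert-butoxide and CO2 to a cationic η3-allyl complex of divalent palladium whose benzylic terminus is attacked by the tethered carboxylate oxygen on the face opposite to the metal, so that the C7a–C1 and O2–C3 bonds form in one flask. The closest known reactions are the carboxylation of aryl Grignard reagents and the Tsuji–Trost asymmetric allylic substitution with carboxylate nucleophiles, and their merger in one pot on a magnesium carboxylate is the untested part. Ring B closes in the 5-exo mode at the allyl terminus (the remaining C=C stays outside the ring), whereas attack at the far terminus would need a seven-membered ring holding a cis alkene. The C3 stereocentre is set by the chiral ligand, because the two diastereomeric η3-allyl complexes (and those from any Z isomer of 6) interconvert by η3–η1–η3 slippage at the unsubstituted CH2 terminus, aided by chloride, and the material funnels through the faster-cyclising complex; the sense of induction is not assigned in advance. The step needs the intramolecular O-alkylation to outrun reionisation of the product (itself an allylic ester) and attack by stray isobutyrate, which the five-membered closure, the low temperature, the near-stoichiometric amount of Grignard reagent and a quench at full conversion should secure.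

Step 6
Reactants: 10 5-bromopent-1-ene; 11 (R)-epichlorohydrin
Product: 13 (R)-1-chlorooct-7-en-2-ol, via pent-4-enylmagnesium bromide 12 (not isolated)
Conditions: Mg, THF; then CuI (10 mol %), 11, −40 to 0 °C; H2O work-up
Reagents that add atoms: none
Why: Copper-catalysed Grignard opening of the epoxide takes place at its unsubstituted carbon and leaves the C–O bond of the stereocentre untouched, so the R configuration of 11 is carried into 13.

Step 7
Reactants: 13 (R)-1-chlorooct-7-en-2-ol
Product: 14 (R)-2-(hex-5-en-1-yl)oxirane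
Conditions: NaOH, H2O/Et2O, rt
Reagents that add atoms: none
Why: Intramolecular Williamson etherification displaces chloride at the primary carbon and does not touch the stereocentre, which keeps the R descriptor.

Step 8
Reactants: 15 acetone N,N-dimethylhydrazone; 16 (R)-2-methyloxirane
Product: 18 (R)-5-(2,2-dimethylhydrazinylidene)hexan-2-ol, via lithium azaenolate 17 (not isolated)
Conditions: n-BuLi, THF, −78 to 0 °C; then 16, 0 °C to rt; H2O
Reagents that add atoms: none
Why: Corey–Enders alkylation of the lithium azaenolate opens the epoxide at its CH2 terminus in an SN2 reaction, so the R carbinol centre of 16 is retained.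

Step 9
Reactants: 18 (R)-5-(2,2-dimethylhydrazinylidene)hexan-2-ol; 14 (R)-2-(hex-5-en-1-yl)oxirane
Product: 20 (2R,8R)-5-(2,2-dimethylhydrazinylidene)tetradec-13-ene-2,8-diol, via dilithio alkoxide azaenolate 19 (not isolated)
Conditions: LiN(iPr)2 (2.2 equiv), THF, −78 to 0 °C; then 14, 0 °C to rt; H2O
Reagents that add atoms: none
Why: The first equivalent of base forms the alkoxide and the second deprotonates the hydrazone at its methyl group, the less substituted α-carbon, and this azaenolate alkylation opens 14 at the CH2 terminus with retention of its R centre.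

Step 10
Reactants: 20 (2R,8R)-5-(2,2-dimethylhydrazinylidene)tetradec-13-ene-2,8-diol
Product: 21 2-[(2R,8R)-2,8-bis(tert-butyldimethylsilyloxy)tetradec-13-en-5-ylidene]-1,1-dimethylhydrazine
Conditions: TBSCl, imidazole, DMF, rt
Reagents that add atoms: tert-butyldimethylsilyl chloride, CC(C)(C)[Si](C)(C)Cl
Why: Silyl ether formation on both secondary alcohols under basic conditions leaves the hydrazone intact and keeps the chain open once the ketone is unmasked.

Step 11
Reactants: 21 2-[(2R,8R)-2,8-bis(tert-butyldimethylsilyloxy)tetradec-13-en-5-ylidene]-1,1-dimethylhydrazine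
Product: 22 (2R,8R)-2,8-bis(tert-butyldimethylsilyloxy)tetradec-13-en-5-one
Conditions: satd aq. oxalic acid, Et2O, rt (two-phase)
Reagents that add atoms: water, O
Why: Two-phase hydrazone hydrolysis with oxalic acid frees the ketone under conditions that secondary TBS ethers withstand, and the silyl ethers prevent premature spiroketalisation.

Step 12
Reactants: 9 (R)-5,7-dimethoxy-3-vinylisobenzofuran-1(3H)-one; 22 (2R,8R)-2,8-bis(tert-butyldimethylsilyloxy)tetradec-13-en-5-one
Product: 23 (R)-3-[(1E,7R,13R)-7,13-bis(tert-butyldimethylsilyloxy)-10-oxotetradec-1-en-1-yl]-5,7-dimethoxyisobenzofuran-1(3H)-one (E isomer drawn; any Z isomer is carried on with it)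
Conditions: second-generation Grubbs catalyst (5 mol %), 1,4-benzoquinone (10 mol %), CH2Cl2, 40 °C; 22 in twofold excess
Reagents that add atoms: none
Why: Olefin cross-metathesis between the terminal alkene of 22 and the less reactive vinyl group of 9 joins C1' to C2' with loss of ethene, benzoquinone is added to suppress ruthenium hydride isomerisation at the allylic C3–H, and the alkene geometry is irrelevant because the double bond is reduced next.

Step 13
Reactants: 23 (R)-3-[(1E,7R,13R)-7,13-bis(tert-butyldimethylsilyloxy)-10-oxotetradec-1-en-1-yl]-5,7-dimethoxyisobenzofuran-1(3H)-one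
Product: 24 (R)-3-[(7R,13R)-7,13-bis(tert-butyldimethylsilyloxy)-10-oxotetradecyl]-5,7-dimethoxyisobenzofuran-1(3H)-one
Conditions: KO2CN=NCO2K (excess), AcOH, CH2Cl2/MeOH, 0 °C to rt
Reagents that add atoms: none
Why: Diimide reduction transfers H2 to the disubstituted alkene in a concerted syn fashion and, unlike hydrogenation over palladium, cannot cleave the allylic and benzylic C3–O bond or reduce the ketone.

Step 14
Reactants: 24 (R)-3-[(7R,13R)-7,13-bis(tert-butyldimethylsilyloxy)-10-oxotetradecyl]-5,7-dimethoxyisobenzofuran-1(3H)-one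
Product: 27 (3R)-5,7-dimethoxy-3-{6-[(2R,5S,7R)-7-methyl-1,6-dioxaspiro[4.4]nonan-2-yl]hexyl}isobenzofuran-1(3H)-one (target), via keto diol 25 (not isolated), via spiro epimer 26 (not isolated)
Conditions: aq. HF (48 %), MeCN, rt; NaHCO3 work-up; preparative HPLC (silica, hexane/EtOAc), target fraction collected; the epimer fraction is passed unconcentrated through a short bed of Amberlyst 15 (rt) and re-injected, and the cycle is repeated until the epimer is used up
Reagents that add atoms: none
Why: HF removes both silyl ethers and the freed dihydroxy ketone 25 closes rings C and D by acid-catalysed spiroketalisation (two 5-exo additions, to the carbonyl and then to the oxocarbenium carbon), in which C2'' and C7'' are fixed and C5'' forms under thermodynamic control as target 27 and its 5''R epimer 26 in expectedly comparable amounts, and because 26 reopens to the same oxocarbenium ion on the sulfonic acid resin and goes back to the column in solution, repeated cycles should funnel the material into the 5''S epimer.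

Compound list
1 | 3,5-dimethoxybenzaldehyde | COc1cc(OC)cc(C=O)c1 | starting material
2 | 2-iodo-3,5-dimethoxybenzaldehyde | COc1cc(OC)c(I)c(C=O)c1 | intermediate
3 | triethyl phosphonoacetate | CCOC(=O)CP(=O)(OCC)OCC | starting material
4 | ethyl (E)-3-(2-iodo-3,5-dimethoxyphenyl)prop-2-enoate | COc1cc(OC)c(I)c(/C=C/C(=O)OCC)c1 | intermediate
5 | (E)-3-(2-iodo-3,5-dimethoxyphenyl)prop-2-en-1-ol | COc1cc(OC)c(I)c(/C=C/CO)c1 | intermediate
6 | tert-butyl (E)-3-(2-iodo-3,5-dimethoxyphenyl)prop-2-en-1-yl carbonate | COc1cc(OC)c(I)c(/C=C/COC(=O)OC(C)(C)C)c1 | intermediate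
7 | chloro{2-[(E)-3-(tert-butoxycarbonyloxy)prop-1-en-1-yl]-4,6-dimethoxyphenyl}magnesium (LiCl complex) | COc1cc(OC)c([Mg]Cl)c(/C=C/COC(=O)OC(C)(C)C)c1 | intermediate
8 | chloromagnesium 2-[(E)-3-(tert-butoxycarbonyloxy)prop-1-en-1-yl]-4,6-dimethoxybenzoate | COc1cc(OC)c(C(=O)O[Mg]Cl)c(/C=C/COC(=O)OC(C)(C)C)c1 | intermediate
9 | (R)-5,7-dimethoxy-3-vinylisobenzofuran-1(3H)-one | COc1cc(OC)c2c(c1)[C@@H](C=C)OC2=O | intermediate
10 | 5-bromopent-1-ene | C=CCCCBr | starting material
11 | (R)-epichlorohydrin, (R)-2-(chloromethyl)oxirane | ClC[C@H]1CO1 | starting material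
12 | pent-4-en-1-ylmagnesium bromide | C=CCCC[Mg]Br | intermediate
13 | (R)-1-chlorooct-7-en-2-ol | ClC[C@H](O)CCCCC=C | intermediate
14 | (R)-2-(hex-5-en-1-yl)oxirane | C=CCCCC[C@@H]1CO1 | intermediate
15 | acetone N,N-dimethylhydrazone | CC(C)=NN(C)C | starting material
16 | (R)-2-methyloxirane | C[C@@H]1CO1 | starting material
17 | lithium azaenolate of acetone N,N-dimethylhydrazone | C=C(C)N([Li])N(C)C | intermediate
18 | (R)-5-(2,2-dimethylhydrazinylidene)hexan-2-ol | C[C@@H](O)CCC(C)=NN(C)C | intermediate
19 | dilithio alkoxide azaenolate of 18 | C=C(CC[C@@H](C)O[Li])N([Li])N(C)C | intermediate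
20 | (2R,8R)-5-(2,2-dimethylhydrazinylidene)tetradec-13-ene-2,8-diol | C=CCCCC[C@@H](O)CCC(CC[C@@H](C)O)=NN(C)C | intermediate
21 | 2-[(2R,8R)-2,8-bis(tert-butyldimethylsilyloxy)tetradec-13-en-5-ylidene]-1,1-dimethylhydrazine | C=CCCCC[C@@H](O[Si](C)(C)C(C)(C)C)CCC(CC[C@@H](C)O[Si](C)(C)C(C)(C)C)=NN(C)C | intermediate
22 | (2R,8R)-2,8-bis(tert-butyldimethylsilyloxy)tetradec-13-en-5-one | C=CCCCC[C@@H](O[Si](C)(C)C(C)(C)C)CCC(=O)CC[C@@H](C)O[Si](C)(C)C(C)(C)C | intermediate
23 | (R)-3-[(1E,7R,13R)-7,13-bis(tert-butyldimethylsilyloxy)-10-oxotetradec-1-en-1-yl]-5,7-dimethoxyisobenzofuran-1(3H)-one | COc1cc(OC)c2c(c1)[C@@H](/C=C/CCCC[C@@H](O[Si](C)(C)C(C)(C)C)CCC(=O)CC[C@@H](C)O[Si](C)(C)C(C)(C)C)OC2=O | intermediate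
24 | (R)-3-[(7R,13R)-7,13-bis(tert-butyldimethylsilyloxy)-10-oxotetradecyl]-5,7-dimethoxyisobenzofuran-1(3H)-one | COc1cc(OC)c2c(c1)[C@@H](CCCCCC[C@@H](O[Si](C)(C)C(C)(C)C)CCC(=O)CC[C@@H](C)O[Si](C)(C)C(C)(C)C)OC2=O | intermediate
25 | (R)-3-[(7R,13R)-7,13-dihydroxy-10-oxotetradecyl]-5,7-dimethoxyisobenzofuran-1(3H)-one | COc1cc(OC)c2c(c1)[C@@H](CCCCCC[C@@H](O)CCC(=O)CC[C@@H](C)O)OC2=O | intermediate
26 | (3R)-5,7-dimethoxy-3-{6-[(2R,5R,7R)-7-methyl-1,6-dioxaspiro[4.4]nonan-2-yl]hexyl}isobenzofuran-1(3H)-one (C5'' epimer, formed and returned to the equilibrium within step 14) | COc1cc(OC)c2c(c1)[C@@H](CCCCCC[C@@H]1CC[C@@]3(CC[C@@H](C)O3)O1)OC2=O | intermediate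
27 | (3R)-5,7-dimethoxy-3-{6-[(2R,5S,7R)-7-methyl-1,6-dioxaspiro[4.4]nonan-2-yl]hexyl}isobenzofuran-1(3H)-one | COc1cc(OC)c2c(c1)[C@@H](CCCCCC[C@@H]1CC[C@]3(CC[C@@H](C)O3)O1)OC2=O | target

Total step count: 14.
Longest linear sequence: 8 steps (1–5 and 12–14; the chain branch 6, 7, 9–14 is equally long).

Steps most likely to fail

1. Step 5 (proposed new method). The Grignard reagent may attack the carbonate or be protonated before carboxylation. The magnesium carboxylate may cyclise too slowly, so that intermolecular attack competes. Enantioface discrimination may be poor. Reversible ionisation of the product may erode its enantiomeric purity.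
Fallback, known chemistry, from 2 back to 9: aldehyde 2 is treated with vinylmagnesium bromide to give racemic 1-(2-iodo-3,5-dimethoxyphenyl)prop-2-en-1-ol F1, which MnO2 oxidises to 1-(2-iodo-3,5-dimethoxyphenyl)prop-2-en-1-one F2. Corey–Bakshi–Shibata reduction with the (S)-methyl oxazaborolidine and BH3·SMe2 should give (R)-1-(2-iodo-3,5-dimethoxyphenyl)prop-2-en-1-ol F3, the aryl group acting as the large substituent. Two equivalents of iPrMgCl·LiCl convert F3 into the doubly magnesiated alkoxide aryl Grignard species F4. CO2 and acidification give (R)-2-(1-hydroxyprop-2-en-1-yl)-4,6-dimethoxybenzoic acid F5, which lactonises with retention to 9. This fallback gives up the one-flask CO2 construction and closes ring B the classical way, through the C7a–C1 and C1–O2 bonds.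

2. Step 12. Ruthenium hydride species may isomerise the vinyl group of 9 into conjugation with ring A. Homodimerisation of 22 may outpace the cross reaction. Conversion of the hindered allylic olefin may stall.
Fallback, known chemistry, from 18 and 9 back to 24: the union is moved to a B-alkyl Suzuki–Miyaura coupling. Hydrazone 18 is alkylated as in step 9 with commercial (R)-2-(but-3-en-1-yl)oxirane F6 to give (2R,8R)-5-(2,2-dimethylhydrazinylidene)dodec-11-ene-2,8-diol F7. Silylation gives the bis-TBS hydrazone F8 and oxalic acid hydrolysis gives (2R,8R)-2,8-bis(tert-butyldimethylsilyloxy)dodec-11-en-5-one F9. Ozonolysis (O3, then PPh3) gives (4R,10R)-4,10-bis(tert-butyldimethylsilyloxy)-7-oxoundecanal F10, and Takai olefination (CrCl2, CHI3) gives (2R,8R,11E)-2,8-bis(tert-butyldimethylsilyloxy)-12-iodododec-11-en-5-one F11. Hydroboration of 9 with 9-BBN gives the B-alkyl borane F12, which is coupled in the same flask with F11 (PdCl2(dppf), AsPh3, Cs2CO3, DMF/THF/H2O) to the (3E)-alkene F13. Hydrogenation (H2, palladium on carbon, EtOAc), now safe because the alkene is remote from the C3–O bond, returns to 24.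

3. Step 14. The equilibrium at C5'' may show no useful preference. The chromatographic resolution of the two spiro epimers may be inefficient at the stage of the final product, so that the return loop over the acid resin becomes laborious.
Fallback, known chemistry, from 20 back to 27: the spiroketal is formed and resolved at the fragment stage. Diol hydrazone 20 is hydrolysed and cyclised (aq. oxalic acid, then camphorsulfonic acid in CH2Cl2) to (2R,5S,7R)-2-(hex-5-en-1-yl)-7-methyl-1,6-dioxaspiro[4.4]nonane F14 and its (2R,5R,7R) epimer F15. These small, non-polar, volatile compounds can be separated on AgNO3-impregnated silica or by preparative gas chromatography, and F15 is re-equilibrated with acid. Cross-metathesis of F14 with 9 under the conditions of step 12 gives (R)-5,7-dimethoxy-3-{(E)-6-[(2R,5S,7R)-7-methyl-1,6-dioxaspiro[4.4]nonan-2-yl]hex-1-en-1-yl}isobenzofuran-1(3H)-one F16. Diimide reduction with 2-nitrobenzenesulfonohydrazide and Et3N (no acid, no ketone present) gives 27. Both later steps are non-acidic, so the C5'' configuration fixed at the fragment stage should be carried through.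

Further compounds
F1 | step 5 | racemic 1-(2-iodo-3,5-dimethoxyphenyl)prop-2-en-1-ol | COc1cc(OC)c(I)c(C(O)C=C)c1
F2 | step 5 | 1-(2-iodo-3,5-dimethoxyphenyl)prop-2-en-1-one | COc1cc(OC)c(I)c(C(=O)C=C)c1
F3 | step 5 | (R)-1-(2-iodo-3,5-dimethoxyphenyl)prop-2-en-1-ol | COc1cc(OC)c(I)c([C@H](O)C=C)c1
F4 | step 5 | doubly magnesiated alkoxide aryl Grignard species from F3 | COc1cc(OC)c([Mg]Cl)c([C@H](O[Mg]Cl)C=C)c1
F5 | step 5 | (R)-2-(1-hydroxyprop-2-en-1-yl)-4,6-dimethoxybenzoic acid | COc1cc(OC)c(C(=O)O)c([C@H](O)C=C)c1
F6 | step 12 | (R)-2-(but-3-en-1-yl)oxirane | C=CCC[C@@H]1CO1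
F7 | step 12 | (2R,8R)-5-(2,2-dimethylhydrazinylidene)dodec-11-ene-2,8-diol | C=CCC[C@@H](O)CCC(CC[C@@H](C)O)=NN(C)C
F8 | step 12 | 2-[(2R,8R)-2,8-bis(tert-butyldimethylsilyloxy)dodec-11-en-5-ylidene]-1,1-dimethylhydrazine | C=CCC[C@@H](O[Si](C)(C)C(C)(C)C)CCC(CC[C@@H](C)O[Si](C)(C)C(C)(C)C)=NN(C)C
F9 | step 12 | (2R,8R)-2,8-bis(tert-butyldimethylsilyloxy)dodec-11-en-5-one | C=CCC[C@@H](O[Si](C)(C)C(C)(C)C)CCC(=O)CC[C@@H](C)O[Si](C)(C)C(C)(C)C
F10 | step 12 | (4R,10R)-4,10-bis(tert-butyldimethylsilyloxy)-7-oxoundecanal | O=CCC[C@@H](O[Si](C)(C)C(C)(C)C)CCC(=O)CC[C@@H](C)O[Si](C)(C)C(C)(C)C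
F11 | step 12 | (2R,8R,11E)-2,8-bis(tert-butyldimethylsilyloxy)-12-iodododec-11-en-5-one | I/C=C/CC[C@@H](O[Si](C)(C)C(C)(C)C)CCC(=O)CC[C@@H](C)O[Si](C)(C)C(C)(C)C
F12 | step 12 | (R)-3-[2-(9-borabicyclo[3.3.1]nonan-9-yl)ethyl]-5,7-dimethoxyisobenzofuran-1(3H)-one | COc1cc(OC)c2c(c1)[C@@H](CCB1C3CCCC1CCC3)OC2=O
F13 | step 12 | (R)-3-[(3E,7R,13R)-7,13-bis(tert-butyldimethylsilyloxy)-10-oxotetradec-3-en-1-yl]-5,7-dimethoxyisobenzofuran-1(3H)-one | COc1cc(OC)c2c(c1)[C@@H](CC/C=C/CC[C@@H](O[Si](C)(C)C(C)(C)C)CCC(=O)CC[C@@H](C)O[Si](C)(C)C(C)(C)C)OC2=O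
F14 | step 14 | (2R,5S,7R)-2-(hex-5-en-1-yl)-7-methyl-1,6-dioxaspiro[4.4]nonane | C=CCCCC[C@@H]1CC[C@]2(CC[C@@H](C)O2)O1
F15 | step 14 | (2R,5R,7R)-2-(hex-5-en-1-yl)-7-methyl-1,6-dioxaspiro[4.4]nonane | C=CCCCC[C@@H]1CC[C@@]2(CC[C@@H](C)O2)O1
F16 | step 14 | (R)-5,7-dimethoxy-3-{(E)-6-[(2R,5S,7R)-7-methyl-1,6-dioxaspiro[4.4]nonan-2-yl]hex-1-en-1-yl}isobenzofuran-1(3H)-one | COc1cc(OC)c2c(c1)[C@@H](/C=C/CCCC[C@@H]1CC[C@]3(CC[C@@H](C)O3)O1)OC2=O
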